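**Retrosynthetic overview**
1. Target 24 comes from acetal 23 (C11 unmasked last). The side-chain carbinol comes from CBS reduction of an isopropenyl ketone, the C4 quaternary centre (methyl plus chain) from a hydrogen-atom-transfer Giese addition to a C4 exocyclic methylene, and the C3 chloride from inversion of a 3α-hydroxy-4-ketone.
2. Ring B is disconnected at C5–C6 and C9–C10 (Diels–Alder) into enone 3 (ring A, from a dearomatized phenol) and silyloxy diene 7, which already carries C6–C9, C11 and C12.
3. Enabling feature: ring B is a cyclohexene whose C7=C8 bond (ester on C8) lies between the two new bonds. Ring A has oxygen at C1 (the enone carbonyl that activates C5=C10) and a masked carbonyl at C4 next to C5, so the cis adduct can be epimerized to the trans decalin.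
4. Two temporary groups are used: a C3 silyl group (sets absolute configuration and the face of the cycloaddition, lost on ketal hydrolysis) and a C7 silyloxy group (removed through the enol triflate).
5. Ring order: ring A first (aromatic precursor), ring B second (key step).

Key step: step 5

Remark: positions are numbered as in the decalin core of the target (C1–C10, ring fusion at C5 and C10, C11 = acetal/formyl carbon on C9, C12 = ester carbon on C8); β is the face of the C10 methyl, α the opposite face; 6 and 7 are expected as Z-rich E/Z mixtures and are drawn as Z.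

**Route**

Step 1
Reactants: 1 4-methoxy-2-methylphenol
Product: 2 4,4-dimethoxy-2-methylcyclohexa-2,5-dien-1-one
Conditions: PhI(OAc)2, MeOH, 0 °C
Reagents that add atoms: methanol, CO
Why: Oxidative dearomatization of a para-methoxyphenol, in which methanol traps the phenoxonium ion para to oxygen to give the quinone monoketal; no stereocenter is formed.

Step 2
Reactants: 2 4,4-dimethoxy-2-methylcyclohexa-2,5-dien-1-one
Product: 3 (5S)-5-[dimethyl(phenyl)silyl]-4,4-dimethoxy-2-methylcyclohex-2-en-1-one
Conditions: PhMe2Si–B(pin), CuCl (5 mol %), chiral imidazolinium salt (carbene precursor, 5.5 mol %), NaOtBu (11 mol %), THF, −78 °C; then MeOH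
Reagents that add atoms: 2-[dimethyl(phenyl)silyl]-4,4,5,5-tetramethyl-1,3,2-dioxaborolane, C[Si](C)(c1ccccc1)B1OC(C)(C)C(C)(C)O1
Why: Enantioselective conjugate silyl addition catalysed by CuCl and the chiral carbene should occur at the unsubstituted enone of the dienone (the 2-methyl enone is slower), the chiral (carbene)Cu–SiMe2Ph species selecting the face that makes the silyl-bearing carbon S.

Step 3
Reactants: 4 methyl acetoacetate; 5 2,2-dimethoxyacetaldehyde
Product: 6 methyl (2Z)-2-acetyl-4,4-dimethoxybut-2-enoate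
Conditions: piperidine (10 mol %), AcOH (10 mol %), 4 Å molecular sieves, CH2Cl2, 0 °C to rt
Reagents that add atoms: none
Why: Knoevenagel condensation of the active methylene with the aldehyde; the alkene geometry is thermodynamic (acetal cis to the ester expected) and no stereocenter is formed.

Step 4
Reactants: 6 methyl (2Z)-2-acetyl-4,4-dimethoxybut-2-enoate
Product: 7 methyl (2Z)-4,4-dimethoxy-2-[1-(triisopropylsilyloxy)ethenyl]but-2-enoate
Conditions: iPr3SiOTf, Et3N, CH2Cl2, 0 °C
Reagents that add atoms: triisopropylsilyl trifluoromethanesulfonate, CC(C)[Si](OS(=O)(=O)C(F)(F)F)(C(C)C)C(C)C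
Why: Soft enolization and O-silylation at the acetyl methyl, the only α-position of the ketone that bears hydrogen, gives the 2-silyloxy diene; no stereocenter is formed.

Step 5
Reactants: 3 (5S)-silyl enone; 7 silyloxy diene
Product: 8 cis-fused Diels–Alder adduct (1-ketone; 4,4-dimethyl ketal; 3β-SiMe2Ph; 10β-methyl; 5β-H; 9α-CH(OMe)2; 7-silyloxy-7-ene-8-carboxylate)
Conditions: toluene (2 M), 100 °C, sealed tube, BHT (cat.); alternatively 12 kbar, CH2Cl2, 25 °C
Reagents that add atoms: none
Why: Thermal normal-demand Diels–Alder reaction, concerted but strongly asynchronous with the C5–C6 bond leading, between the 2-methyl enone C5=C10 of 3 and the push–pull diene 7. The closest known reaction type is the Diels–Alder addition of 2-silyloxy dienes to 5-substituted 2-methylcyclohex-2-enones, which gives cis-fused adducts anti to the 5-substituent. Ring B is closed by an intermolecular suprafacial [4+2] with both new bonds on one face of ring A, hence the cis fusion that step 7 corrects. C10 and C5 are controlled by the pseudoequatorial C3 silyl group and the axial ketal methoxy on the same face, so the diene should add to the α face and the C10 methyl end β; C9 follows from the endo transition state and is reset in steps 8 and 9. The step needs regioselectivity (C6 to C5, C9 to C10), which matched polarity secures: the C7 silyloxy group makes C6 the nucleophilic terminus for the enone β-carbon C5, the C8 ester makes C9 the electrophilic terminus for the α-carbon C10, and the only other C=C of ring A was consumed in step 2.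

Step 6
Reactants: 8 cis-fused Diels–Alder adduct
Product: 9 1α-alcohol of the cis-fused adduct
Conditions: LiBH(s-Bu)3, THF, −78 °C; aq. NH4Cl
Reagents that add atoms: none
Why: Bulky-hydride reduction of the only ketone; in the cis-fused adduct the α face of C1 is blocked by the axial C5–C6 bond, so hydride should enter from the β face and give the 1α (axial) alcohol.

Step 7
Reactants: 9 1α-alcohol of the cis-fused adduct
Product: 11 trans-fused 1α-hydroxy-4-ketone (5α-H), via cis-fused 4-ketone 10 (not isolated)
Conditions: PPTS, acetone/H2O (10:1), rt; then DBU, CH2Cl2, rt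
Reagents that add atoms: water, O
Why: Acid hydrolysis of the dimethyl ketal, assisted by the β-silyl group that is lost as silanol (protodesilylation of the α-silyl ketone), is followed by base-mediated epimerization at C5 next to the new C4 ketone, which should give the more stable trans-fused decalone under thermodynamic control.

Step 8
Reactants: 11 trans-fused 1α-hydroxy-4-ketone
Product: 12 alkylidene keto ester (7-ketone; C8=C9; acetal on C9)
Conditions: Pd(OAc)2 (1.1 equiv), MeCN, rt
Reagents that add atoms: none
Why: Saegusa–Ito oxidation of the silyl enol ether, in which palladation at C8 and β-hydride elimination of H-9 (the only β-hydrogen) give the C8=C9 keto ester and erase the C9 stereocenter.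

Step 9
Reactants: 12 alkylidene keto ester
Product: 13 β-keto ester with 9β-acetal (drawn as the enol)
Conditions: [(Ph3P)CuH]6 (0.4 equiv), benzene, H2O (5 equiv), rt
Reagents that add atoms: none
Why: Chemoselective conjugate reduction of the doubly activated alkene by [(Ph3P)CuH]6; hydride should add to C9 from the α face, anti to the axial C10 methyl, placing the acetal 9β (equatorial) and leaving the isolated C4 ketone untouched.

Step 10
Reactants: 13 β-keto ester with 9β-acetal
Product: 14 C7 enol triflate
Conditions: NaH (1.05 equiv), THF, 0 °C; then PhNTf2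
Reagents that add atoms: N-phenylbis(trifluoromethanesulfonimide), O=S(=O)(N(c1ccccc1)S(=O)(=O)C(F)(F)F)C(F)(F)F
Why: O-sulfonylation of the sodium enolate of the β-keto ester, which is far more acidic than the C4 ketone or the alcohol, gives the enol triflate without touching a stereocenter.

Step 11
Reactants: 14 C7 enol triflate
Product: 15 C7=C8 conjugated methyl ester (4-ketone; 1α-OH; 9β-acetal)
Conditions: Pd(OAc)2 (5 mol %), PPh3 (10 mol %), HCO2H, Et3N, DMF, 60 °C
Reagents that add atoms: none
Why: Formate reduction of the enol triflate catalysed by Pd(OAc)2/PPh3 (oxidative addition, formate exchange, decarboxylation, reductive elimination) replaces the triflate by hydrogen and keeps the alkene at C7=C8.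

Step 12
Reactants: 15 conjugated ester 4-ketone
Product: 17 3α-hydroxy-4-ketone, via 3α-anilinooxy ketone 16 (not isolated)
Conditions: L-proline (20 mol %), PhNO (2.5 equiv), DMSO, rt; then CuSO4·5H2O (30 mol %), MeOH, 0 °C
Reagents that add atoms: nitrosobenzene, O=Nc1ccccc1
Why: Proline-catalysed α-aminoxylation through the less substituted enamine of the only ketone (toward C3), the L-catalyst delivering oxygen to the α (axial) face, followed by N–O cleavage to the 3α-hydroxy ketone.

Step 13
Reactants: 17 3α-hydroxy-4-ketone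
Product: 18 3β-chloro-4-ketone
Conditions: PPh3 (1.3 equiv), CCl4, MeCN, 0 °C to rt
Reagents that add atoms: carbon tetrachloride, ClC(Cl)(Cl)Cl
Why: Appel reaction, in which SN2 displacement of the alkoxyphosphonium at the carbon α to the ketone proceeds with inversion and turns the axial 3α-alcohol into the equatorial 3β-chloride, while the neopentyl 1α-alcohol cannot be displaced.

Step 14
Reactants: 18 3β-chloro-4-ketone
Product: 19 3β-chloro-4-methylidene compound
Conditions: Cp2Ti(μ-CH2)(μ-Cl)AlMe2 (2.2 equiv), pyridine (cat.), THF, −40 to 0 °C; aq. NaOH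
Reagents that add atoms: μ-chloro-μ-methylene-bis(cyclopentadienyl)titanium dimethylaluminium, C[Al-]1(C)C[Ti](C2C=CC=C2)(C2C=CC=C2)[Cl+]1
Why: Tebbe olefination, in which the titanium methylidene released by pyridine adds to the C4 ketone and the oxatitanacyclobutane collapses to the exocyclic methylene, runs under non-basic conditions that should preserve the α-chloro stereocenter and, at low temperature, spare the less reactive conjugated ester (one equivalent of reagent is held by the 1α-hydroxyl and released on work-up).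

Step 15
Reactants: 19 3β-chloro-4-methylidene compound; 20 N-methoxy-N-methylprop-2-enamide
Product: 21 C4-quaternary Weinreb amide (4β-methyl; 4α-chain)
Conditions: Fe(acac)3 (30 mol %), PhSiH3 (2.5 equiv), EtOH/ethylene glycol (5:1), 60 °C
Reagents that add atoms: none
Why: Metal-hydride hydrogen-atom-transfer Giese addition, in which the Fe–H species formed from Fe(acac)3 and PhSiH3 delivers a hydrogen atom to the methylene carbon (which becomes the C4 methyl) and the tertiary C4 radical should add to the acrylamide from the α face, anti to the axial C10 methyl, so the chain is α and the new methyl β.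

Step 16
Reactants: 21 C4-quaternary Weinreb amide
Product: 22 isopropenyl ketone
Conditions: CH2=C(CH3)MgBr (2.5 equiv), THF, −78 to 0 °C; aq. NH4Cl
Reagents that add atoms: isopropenylmagnesium bromide, C=C(C)[Mg]Br
Why: Weinreb ketone synthesis, in which the chelated tetrahedral intermediate stops at the ketone and the amide reacts faster than the hindered conjugated methyl ester; no stereocenter is formed.

Step 17
Reactants: 22 isopropenyl ketone
Product: 23 (3R)-allylic alcohol with C11 acetal
Conditions: (S)-2-methyl-CBS-oxazaborolidine (20 mol %), catecholborane, toluene, −78 °C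
Reagents that add atoms: none
Why: Corey–Bakshi–Shibata reduction of the enone, in which the isopropenyl group acts as the large substituent so the S catalyst should give the R allylic alcohol by reagent control.

Step 18
Reactants: 23 (3R)-allylic alcohol with C11 acetal
Product: 24 CNP0159496.2
Conditions: PPTS, acetone/H2O (4:1), 40 °C
Reagents that add atoms: water, O
Why: Mild acid hydrolysis of the dimethyl acetal releases the C11 aldehyde without enolization, so the 9β configuration set in step 9 should be kept.

**Compound list**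
1 | 4-methoxy-2-methylphenol | Cc1cc(OC)ccc1O | starting material
2 | 4,4-dimethoxy-2-methylcyclohexa-2,5-dien-1-one | COC1(OC)C=CC(=O)C(C)=C1 | intermediate
3 | (5S)-5-[dimethyl(phenyl)silyl]-4,4-dimethoxy-2-methylcyclohex-2-en-1-one | COC1(OC)[C@@H]([Si](C)(C)c2ccccc2)CC(=O)C(C)=C1 | intermediate
4 | methyl acetoacetate | CC(=O)CC(=O)OC | starting material
5 | 2,2-dimethoxyacetaldehyde | COC(OC)C=O | starting material
6 | methyl (2Z)-2-acetyl-4,4-dimethoxybut-2-enoate | CC(=O)/C(=C/C(OC)OC)C(=O)OC | intermediate
7 | methyl (2Z)-4,4-dimethoxy-2-[1-(triisopropylsilyloxy)ethenyl]but-2-enoate | C=C(O[Si](C(C)C)(C(C)C)C(C)C)/C(=C/C(OC)OC)C(=O)OC | intermediate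
8 | methyl 9α-(dimethoxymethyl)-3β-[dimethyl(phenyl)silyl]-4,4-dimethoxy-10β-methyl-1-oxo-7-(triisopropylsilyloxy)-5β-decal-7-ene-8-carboxylate (cis-fused) | COC1(OC)[C@@H]([Si](C)(C)c3ccccc3)CC(=O)[C@]2(C)[C@H](C(OC)OC)C(C(=O)OC)=C(O[Si](C(C)C)(C(C)C)C(C)C)C[C@H]12 | intermediate
9 | methyl 9α-(dimethoxymethyl)-3β-[dimethyl(phenyl)silyl]-1α-hydroxy-4,4-dimethoxy-10β-methyl-7-(triisopropylsilyloxy)-5β-decal-7-ene-8-carboxylate | COC1(OC)[C@@H]([Si](C)(C)c3ccccc3)C[C@H](O)[C@]2(C)[C@H](C(OC)OC)C(C(=O)OC)=C(O[Si](C(C)C)(C(C)C)C(C)C)C[C@H]12 | intermediate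
10 | methyl 9α-(dimethoxymethyl)-1α-hydroxy-10β-methyl-4-oxo-7-(triisopropylsilyloxy)-5β-decal-7-ene-8-carboxylate (cis-fused) | O=C1CC[C@H](O)[C@]2(C)[C@H](C(OC)OC)C(C(=O)OC)=C(O[Si](C(C)C)(C(C)C)C(C)C)C[C@H]12 | intermediate
11 | methyl 9α-(dimethoxymethyl)-1α-hydroxy-10β-methyl-4-oxo-7-(triisopropylsilyloxy)-5α-decal-7-ene-8-carboxylate (trans-fused) | O=C1CC[C@H](O)[C@]2(C)[C@H](C(OC)OC)C(C(=O)OC)=C(O[Si](C(C)C)(C(C)C)C(C)C)C[C@@H]12 | intermediate
12 | methyl 9-(dimethoxymethyl)-1α-hydroxy-10β-methyl-4,7-dioxo-5α-decal-8-ene-8-carboxylate | O=C1CC[C@H](O)[C@]2(C)C(C(OC)OC)=C(C(=O)OC)C(=O)C[C@@H]12 | intermediate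
13 | methyl 9β-(dimethoxymethyl)-1α,7-dihydroxy-10β-methyl-4-oxo-5α-decal-7-ene-8-carboxylate (enol form of the β-keto ester) | O=C1CC[C@H](O)[C@]2(C)[C@@H](C(OC)OC)C(C(=O)OC)=C(O)C[C@@H]12 | intermediate
14 | methyl 9β-(dimethoxymethyl)-1α-hydroxy-10β-methyl-4-oxo-7-(trifluoromethylsulfonyloxy)-5α-decal-7-ene-8-carboxylate | O=C1CC[C@H](O)[C@]2(C)[C@@H](C(OC)OC)C(C(=O)OC)=C(OS(=O)(=O)C(F)(F)F)C[C@@H]12 | intermediate
15 | methyl 9β-(dimethoxymethyl)-1α-hydroxy-10β-methyl-4-oxo-5α-decal-7-ene-8-carboxylate | O=C1CC[C@H](O)[C@]2(C)[C@@H](C(OC)OC)C(C(=O)OC)=CC[C@@H]12 | intermediate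
16 | methyl 3α-(anilinooxy)-9β-(dimethoxymethyl)-1α-hydroxy-10β-methyl-4-oxo-5α-decal-7-ene-8-carboxylate | O=C1[C@H](ONc3ccccc3)C[C@H](O)[C@]2(C)[C@@H](C(OC)OC)C(C(=O)OC)=CC[C@@H]12 | intermediate
17 | methyl 9β-(dimethoxymethyl)-1α,3α-dihydroxy-10β-methyl-4-oxo-5α-decal-7-ene-8-carboxylate | O=C1[C@H](O)C[C@H](O)[C@]2(C)[C@@H](C(OC)OC)C(C(=O)OC)=CC[C@@H]12 | intermediate
18 | methyl 3β-chloro-9β-(dimethoxymethyl)-1α-hydroxy-10β-methyl-4-oxo-5α-decal-7-ene-8-carboxylate | O=C1[C@@H](Cl)C[C@H](O)[C@]2(C)[C@@H](C(OC)OC)C(C(=O)OC)=CC[C@@H]12 | intermediate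
19 | methyl 3β-chloro-9β-(dimethoxymethyl)-1α-hydroxy-10β-methyl-4-methylidene-5α-decal-7-ene-8-carboxylate | C=C1[C@@H](Cl)C[C@H](O)[C@]2(C)[C@@H](C(OC)OC)C(C(=O)OC)=CC[C@@H]12 | intermediate
20 | N-methoxy-N-methylprop-2-enamide | C=CC(=O)N(C)OC | starting material
21 | methyl 3β-chloro-9β-(dimethoxymethyl)-1α-hydroxy-4α-{3-[methoxy(methyl)amino]-3-oxopropyl}-4β,10β-dimethyl-5α-decal-7-ene-8-carboxylate | CON(C)C(=O)CC[C@]1(C)[C@@H](Cl)C[C@H](O)[C@]2(C)[C@@H](C(OC)OC)C(C(=O)OC)=CC[C@@H]12 | intermediate
22 | methyl 3β-chloro-9β-(dimethoxymethyl)-1α-hydroxy-4β,10β-dimethyl-4α-(4-methyl-3-oxopent-4-enyl)-5α-decal-7-ene-8-carboxylate | C=C(C)C(=O)CC[C@]1(C)[C@@H](Cl)C[C@H](O)[C@]2(C)[C@@H](C(OC)OC)C(C(=O)OC)=CC[C@@H]12 | intermediate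
23 | methyl 3β-chloro-9β-(dimethoxymethyl)-1α-hydroxy-4α-[(3R)-3-hydroxy-4-methylpent-4-enyl]-4β,10β-dimethyl-5α-decal-7-ene-8-carboxylate | C=C(C)[C@H](O)CC[C@]1(C)[C@@H](Cl)C[C@H](O)[C@]2(C)[C@@H](C(OC)OC)C(C(=O)OC)=CC[C@@H]12 | intermediate
24 | methyl 3β-chloro-9β-formyl-1α-hydroxy-4α-[(3R)-3-hydroxy-4-methylpent-4-enyl]-4β,10β-dimethyl-5α-decal-7-ene-8-carboxylate (CNP0159496.2) | C=C(C)[C@H](O)CC[C@]1(C)[C@@H](Cl)C[C@H](O)[C@]2(C)[C@@H](C=O)C(C(=O)OC)=CC[C@@H]12 | target

**Step count and risks**
Total: 18 steps. Longest linear sequence: 16 steps (1 to 24 through steps 1, 2 and 5–18; the diene branch, steps 3 and 4, joins at step 5).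

Steps most likely to fail:

1. Step 5. The cycloaddition may be too slow at the hindered enone β-carbon next to the ketal, so that thermal decomposition of the diene competes, and facial control may be incomplete. Fallback: a stepwise anionic double Michael annulation that sets out from 3 and 6. Ketone 6 is deprotonated at the acetyl methyl with LiN(SiMe3)2 (THF, −78 °C) and 3 is added. Michael addition at C5 and, on warming to 0 °C, intramolecular Michael addition of the resulting C10 enolate to C9 should give the cis-fused β-keto ester F1. O-silylation of its enol (iPr3SiOTf, Et3N) returns to 8.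

2. Step 15. The tertiary radical next to the C–Cl bond may be reduced by the Fe–H/silane system before it adds to the acrylamide, may lose a chlorine atom at 60 °C, and some addition may occur from the β face. Fallback: a photoredox radical route from a tertiary alcohol, setting out from 18, which forms the radical at room temperature without a metal hydride. The 1α-hydroxyl is silylated (Et3SiOTf, 2,6-lutidine, −78 °C) to the triethylsilyl ether F2. MeMgBr/CeCl3 (THF, −78 °C) gives the tertiary chlorohydrin F3. Acylation with N-(chlorooxalyloxy)phthalimide (Et3N, DMAP) gives the N-phthalimidoyl oxalate F4. Irradiation with blue light in the presence of Ru(bpy)3(PF6)2, diethyl 1,4-dihydro-2,6-dimethylpyridine-3,5-dicarboxylate, iPr2NEt·HBF4 and 20 should generate the same C4 radical by double decarboxylation and give the silyl-protected Giese adduct F5. HF·pyridine then removes the silyl ether and returns to 21.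

3. Step 14. Enolization or ionization at the α-chloro ketone under the Lewis-acidic Me2AlCl set free from Cp2Ti(μ-CH2)(μ-Cl)AlMe2 could epimerize or eliminate the C3 chloride, and the free hydroxyl and the ester may consume reagent. Fallback: a two-stage Peterson olefination that sets out from 18. Me3SiCH2MgCl/CeCl3 (THF, −78 °C) adds to the C4 ketone to give the β-hydroxysilane F6. KN(SiMe3)2 (THF, 0 °C) then induces syn-elimination of silanolate and returns to 19; the C4 alkoxide and the C3 chloride cannot close to an epoxide because they are not antiperiplanar.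

Further compounds
F1 | step 5 | methyl 9α-(dimethoxymethyl)-3β-[dimethyl(phenyl)silyl]-7-hydroxy-4,4-dimethoxy-10β-methyl-1-oxo-5β-decal-7-ene-8-carboxylate (cis-fused; enol form) | COC1(OC)[C@@H]([Si](C)(C)c3ccccc3)CC(=O)[C@]2(C)[C@H](C(OC)OC)C(C(=O)OC)=C(O)C[C@H]12
F2 | step 15 | methyl 3β-chloro-9β-(dimethoxymethyl)-10β-methyl-4-oxo-1α-(triethylsilyloxy)-5α-decal-7-ene-8-carboxylate | O=C1[C@@H](Cl)C[C@H](O[Si](CC)(CC)CC)[C@]2(C)[C@@H](C(OC)OC)C(C(=O)OC)=CC[C@@H]12
F3 | step 15 | methyl 3β-chloro-9β-(dimethoxymethyl)-4β-hydroxy-4α,10β-dimethyl-1α-(triethylsilyloxy)-5α-decal-7-ene-8-carboxylate | C[C@]1(O)[C@@H](Cl)C[C@H](O[Si](CC)(CC)CC)[C@]2(C)[C@@H](C(OC)OC)C(C(=O)OC)=CC[C@@H]12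
F4 | step 15 | N-phthalimidoyl oxalate of F3 at the C4 oxygen | C[C@]1(OC(=O)C(=O)ON3C(=O)c4ccccc4C3=O)[C@@H](Cl)C[C@H](O[Si](CC)(CC)CC)[C@]2(C)[C@@H](C(OC)OC)C(C(=O)OC)=CC[C@@H]12
F5 | step 15 | 1α-O-triethylsilyl ether of 21 | CON(C)C(=O)CC[C@]1(C)[C@@H](Cl)C[C@H](O[Si](CC)(CC)CC)[C@]2(C)[C@@H](C(OC)OC)C(C(=O)OC)=CC[C@@H]12
F6 | step 14 | methyl 3β-chloro-9β-(dimethoxymethyl)-1α,4β-dihydroxy-10β-methyl-4α-[(trimethylsilyl)methyl]-5α-decal-7-ene-8-carboxylate | C[Si](C)(C)C[C@]1(O)[C@@H](Cl)C[C@H](O)[C@]2(C)[C@@H](C(OC)OC)C(C(=O)OC)=CC[C@@H]12
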